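**Strategy.** Ring A is made last, by disconnecting its C2–C3 and C1–C6 bonds. The feature exploited is that C1 (ester-bearing) and C2 (aroyl-bearing) of ring A are neighbours, as the two carbons of a doubly activated alkyne would be, while C3(OMe), C4, C5(OH) and C6 carry the 1,3-dioxygenation of an acetoacetate-derived ketene-acetal diene. One regiocontrolled [4+2] cycloaddition with loss of methanol therefore closes ring A, forms both bonds and delivers OMe at C3 and free OH at C5 already distinguished, with the crowded diaryl ketone carbonyl in place beforehand. The precursor is a ring B aroylpropiolate (ynone ester) whose two ortho oxygens are masked as benzyl and methoxymethyl ethers.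

Key step: step 9

Remark on the chemistry: ring A is numbered from the ester-bearing carbon (C1) through the aroyl-bearing carbon (C2). The target is achiral, and the two ring B oxygens are equivalent until one is acetylated. Compounds 5, 9 and 10 are racemic and their stereocentre is erased in the same or the next step.

**Route**

Step 1
Reactants: 1 orcinol (5-methylbenzene-1,3-diol)
Product: 2 3-(benzyloxy)-5-methylphenol
Conditions: 1 (2 equiv), BnBr (1 equiv), K2CO3, DMF, rt
Reagents that add atoms: benzyl bromide, BrCc1ccccc1
Why: Williamson ether synthesis in which an excess of the cheap diphenol biases alkylation toward the mono-ether, which should be separable from water-soluble orcinol and from the non-acidic dibenzyl ether by extraction into aqueous base.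

Step 2
Reactants: 2 3-(benzyloxy)-5-methylphenol
Product: 3 1-(benzyloxy)-3-(methoxymethoxy)-5-methylbenzene
Conditions: MOMCl, iPr2NEt, CH2Cl2, 0 °C to rt
Reagents that add atoms: chloromethyl methyl ether, COCCl
Why: O-alkylation of the remaining phenol by the reactive α-chloro ether (acetal protection) differentiates the two ring B oxygens and installs a strong ortho-directing group.

Step 3
Reactants: 3 1-(benzyloxy)-3-(methoxymethoxy)-5-methylbenzene
Product: 6 2-(benzyloxy)-6-(methoxymethoxy)-4-methylbenzaldehyde, via aryllithium 4 (not isolated), via lithium hemiaminal alkoxide 5 (not isolated)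
Conditions: n-BuLi, TMEDA, THF, 0 °C; DMF, 0 °C to rt; H2O
Reagents that add atoms: N,N-dimethylformamide, CN(C)C=O
Why: Directed ortho-metalation removes the most acidic ring hydrogen, the one flanked by the chelating OMOM group and the OBn group, and formylation of the aryllithium with DMF gives the aldehyde when the hemiaminal alkoxide collapses on hydrolysis.

Step 4
Reactants: 6 2-(benzyloxy)-6-(methoxymethoxy)-4-methylbenzaldehyde; 7 methyl propiolate
Product: 10 methyl 4-[2-(benzyloxy)-6-(methoxymethoxy)-4-methylphenyl]-4-hydroxybut-2-ynoate (racemic), via lithium acetylide 8 (not isolated), via lithium alkoxide 9 (not isolated)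
Conditions: 7, LiN(SiMe3)2, THF, −78 °C; then 6, −78 °C; AcOH, −78 °C
Reagents that add atoms: none
Why: 1,2-Addition of a lithium acetylide to a non-enolisable aldehyde at −78 °C, where methyl lithiopropiolate is stable, with a cold acidic quench to prevent reversal; the carbinol stereocentre forms racemic and is removed in step 5.

Step 5
Reactants: 10 methyl 4-[2-(benzyloxy)-6-(methoxymethoxy)-4-methylphenyl]-4-hydroxybut-2-ynoate
Product: 11 methyl 4-[2-(benzyloxy)-6-(methoxymethoxy)-4-methylphenyl]-4-oxobut-2-ynoate
Conditions: Dess–Martin periodinane, CH2Cl2, 0 °C to rt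
Reagents that add atoms: none
Why: Dess–Martin oxidation of a secondary benzylic and propargylic alcohol proceeds under nearly neutral conditions that spare the MOM and benzyl ethers and the electrophilic ynoate.

Step 6
Reactants: 12 acetyl chloride; 13 1,1-dichloroethene
Product: 15 4,4-dichlorobut-3-en-2-one, via trichloro ketone 14 (not isolated)
Conditions: AlCl3, CH2Cl2, 0 °C to rt; ice–water; steam distillation
Reagents that add atoms: none
Why: Friedel–Crafts-type acylation of an alkene, in which the acylium ion adds to the CH2 terminus of the dichloroalkene, chloride capture gives the trichloro ketone, and β-elimination of HCl during distillation gives the conjugated dichlorovinyl ketone.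

Step 7
Reactants: 15 4,4-dichlorobut-3-en-2-one
Product: 17 4,4-dimethoxybut-3-en-2-one, via chloro methoxy enone 16 (not isolated)
Conditions: NaOMe (2.2 equiv), MeOH, 0 °C to rt
Reagents that add atoms: sodium methoxide, [Na+].[O-]C
Why: Two successive addition–elimination reactions (nucleophilic vinylic substitution) of methoxide at the β-carbon of the enone replace both chlorides and give the ketene acetal.

Step 8
Reactants: 17 4,4-dimethoxybut-3-en-2-one
Product: 19 1,1-dimethoxy-3-(trimethylsilyloxy)buta-1,3-diene, via lithium dienolate 18 (not isolated)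
Conditions: LiN(iPr)2, THF, −78 °C; Me3SiCl, −78 °C to rt; non-aqueous work-up, distillation
Reagents that add atoms: chlorotrimethylsilane, C[Si](C)(C)Cl
Why: Kinetic deprotonation of the only enolisable position (the acetyl methyl group) and O-silylation of the dienolate is standard silyl enol ether formation, and the moisture-sensitive diene is isolated without contact with water.

Step 9
Reactants: 11 methyl 4-[2-(benzyloxy)-6-(methoxymethoxy)-4-methylphenyl]-4-oxobut-2-ynoate; 19 1,1-dimethoxy-3-(trimethylsilyloxy)buta-1,3-diene
Product: 22 methyl 2-[2-(benzyloxy)-6-(methoxymethoxy)-4-methylbenzoyl]-5-hydroxy-3-methoxybenzoate, via cycloadduct 20 (not isolated), via aryl silyl ether 21 (not isolated)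
Conditions: 19 (2 equiv), toluene, 0 °C to rt; then 0.1 M aq HCl, THF, 0 °C
Reagents that add atoms: none
Why: The electron-rich ketene-acetal diene 19 should add to the doubly activated alkyne of 11 in a strongly asynchronous normal-demand Diels–Alder reaction, its CH2 terminus bonding first (Michael-like) to C1 and its dimethoxy carbon then to C2, to give the 1,4-cyclohexadiene ketal 20, which aromatises by 1,4-elimination of methanol to 21 and is desilylated by the dilute acid to phenol 22. The closest known reaction type is the cycloaddition of 1,1-dialkoxy-3-silyloxybuta-1,3-dienes with acetylenic esters and ynones, which gives resorcinol monomethyl ethers directly. Ring A, the only ring formed, closes in the intermolecular [4+2] mode through the bonds C1–C6 and C2–C3 (should the addition be stepwise, the second bond is a six-membered closure of the allenolate carbon C2 onto the dialkoxycarbenium carbon C3). No stereocentre is created, because 20 has none and 22 is a planar arene. The selectivity needed is regiochemical, and it is secured by the ketone being a stronger acceptor than the ester, so that the alkyne carbon β to the ketone (C1, which bears the ester) is the more electrophilic and takes the CH2 terminus, while the twisted di-ortho-substituted ring B cannot weaken the carbonyl by donation. Chemoselectivity is secured by the absence of free phenols in 11 and by a brief, cold acid treatment that the MOM ether should survive.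

Step 10
Reactants: 22 methyl 2-[2-(benzyloxy)-6-(methoxymethoxy)-4-methylbenzoyl]-5-hydroxy-3-methoxybenzoate
Product: 23 methyl 5-(benzyloxy)-2-[2-(benzyloxy)-6-(methoxymethoxy)-4-methylbenzoyl]-3-methoxybenzoate
Conditions: BnBr, K2CO3, DMF, rt
Reagents that add atoms: benzyl bromide, BrCc1ccccc1
Why: Williamson etherification of the only free phenol, acidified by the para ketone, proceeds under mild carbonate conditions that leave the methyl ester and the MOM ether untouched.

Step 11
Reactants: 23 methyl 5-(benzyloxy)-2-[2-(benzyloxy)-6-(methoxymethoxy)-4-methylbenzoyl]-3-methoxybenzoate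
Product: 24 methyl 5-(benzyloxy)-2-[2-(benzyloxy)-6-hydroxy-4-methylbenzoyl]-3-methoxybenzoate
Conditions: HCl (1 M in MeOH), THF, 45 °C
Reagents that add atoms: none
Why: Acid-catalysed acetal methanolysis cleaves the MOM ether, while the benzyl ethers and the ketone are inert and the methyl ester cannot change in methanol.

Step 12
Reactants: 24 methyl 5-(benzyloxy)-2-[2-(benzyloxy)-6-hydroxy-4-methylbenzoyl]-3-methoxybenzoate
Product: 25 methyl 2-[2-(acetyloxy)-6-(benzyloxy)-4-methylbenzoyl]-5-(benzyloxy)-3-methoxybenzoate
Conditions: Ac2O, pyridine, DMAP (cat.), CH2Cl2, rt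
Reagents that add atoms: acetic anhydride, CC(=O)OC(C)=O
Why: DMAP-catalysed acylation (nucleophilic catalysis) acetylates the single free phenol despite its hydrogen bond to the ketone, and no other nucleophilic site is present.

Step 13
Reactants: 25 methyl 2-[2-(acetyloxy)-6-(benzyloxy)-4-methylbenzoyl]-5-(benzyloxy)-3-methoxybenzoate
Product: 26 penibenzophenone C, methyl 2-[2-(acetyloxy)-6-hydroxy-4-methylbenzoyl]-5-hydroxy-3-methoxybenzoate
Conditions: H2 (1 atm), 10% Pd/C, EtOAc, rt
Reagents that add atoms: none
Why: Heterogeneous catalytic hydrogenolysis cleaves both benzyl aryl ethers in a neutral aprotic solvent, in which the aryl acetate, the methyl ester and the hindered, twisted diaryl ketone should persist.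

**Compound list**

1 | orcinol (5-methylbenzene-1,3-diol) | Cc1cc(O)cc(O)c1 | starting material
2 | 3-(benzyloxy)-5-methylphenol | Cc1cc(O)cc(OCc2ccccc2)c1 | intermediate
3 | 1-(benzyloxy)-3-(methoxymethoxy)-5-methylbenzene | COCOc1cc(C)cc(OCc2ccccc2)c1 | intermediate
4 | [2-(benzyloxy)-6-(methoxymethoxy)-4-methylphenyl]lithium | [Li]c1c(OCOC)cc(C)cc1OCc1ccccc1 | intermediate (not isolated)
5 | lithium [2-(benzyloxy)-6-(methoxymethoxy)-4-methylphenyl](dimethylamino)methanolate (racemic) | CN(C)C(O[Li])c1c(OCOC)cc(C)cc1OCc1ccccc1 | intermediate (not isolated)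
6 | 2-(benzyloxy)-6-(methoxymethoxy)-4-methylbenzaldehyde | COCOc1cc(C)cc(OCc2ccccc2)c1C=O | intermediate
7 | methyl propiolate (methyl prop-2-ynoate) | C#CC(=O)OC | starting material
8 | methyl 3-lithioprop-2-ynoate | [Li]C#CC(=O)OC | intermediate (not isolated)
9 | lithium alkoxide of 10 (racemic) | COC(=O)C#CC(O[Li])c1c(OCOC)cc(C)cc1OCc1ccccc1 | intermediate (not isolated)
10 | methyl 4-[2-(benzyloxy)-6-(methoxymethoxy)-4-methylphenyl]-4-hydroxybut-2-ynoate (racemic) | COC(=O)C#CC(O)c1c(OCOC)cc(C)cc1OCc1ccccc1 | intermediate
11 | methyl 4-[2-(benzyloxy)-6-(methoxymethoxy)-4-methylphenyl]-4-oxobut-2-ynoate | COC(=O)C#CC(=O)c1c(OCOC)cc(C)cc1OCc1ccccc1 | intermediate (key-step precursor)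
12 | acetyl chloride | CC(=O)Cl | starting material
13 | 1,1-dichloroethene | C=C(Cl)Cl | starting material
14 | 4,4,4-trichlorobutan-2-one | CC(=O)CC(Cl)(Cl)Cl | intermediate (not isolated)
15 | 4,4-dichlorobut-3-en-2-one | CC(=O)C=C(Cl)Cl | intermediate
16 | 4-chloro-4-methoxybut-3-en-2-one (alkene geometry not defined) | COC(Cl)=CC(C)=O | intermediate (not isolated)
17 | 4,4-dimethoxybut-3-en-2-one | COC(OC)=CC(C)=O | intermediate
18 | lithium 4,4-dimethoxybuta-1,3-dien-2-olate | [Li]OC(=C)C=C(OC)OC | intermediate (not isolated)
19 | 1,1-dimethoxy-3-(trimethylsilyloxy)buta-1,3-diene | COC(OC)=CC(=C)O[Si](C)(C)C | intermediate (key-step precursor)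
20 | methyl 2-[2-(benzyloxy)-6-(methoxymethoxy)-4-methylbenzoyl]-3,3-dimethoxy-5-(trimethylsilyloxy)cyclohexa-1,4-diene-1-carboxylate | COC(=O)C1=C(C(=O)c2c(OCOC)cc(C)cc2OCc2ccccc2)C(OC)(OC)C=C(O[Si](C)(C)C)C1 | intermediate (not isolated)
21 | methyl 2-[2-(benzyloxy)-6-(methoxymethoxy)-4-methylbenzoyl]-3-methoxy-5-(trimethylsilyloxy)benzoate | COC(=O)c1cc(O[Si](C)(C)C)cc(OC)c1C(=O)c1c(OCOC)cc(C)cc1OCc1ccccc1 | intermediate (not isolated)
22 | methyl 2-[2-(benzyloxy)-6-(methoxymethoxy)-4-methylbenzoyl]-5-hydroxy-3-methoxybenzoate | COC(=O)c1cc(O)cc(OC)c1C(=O)c1c(OCOC)cc(C)cc1OCc1ccccc1 | intermediate (key-step product)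
23 | methyl 5-(benzyloxy)-2-[2-(benzyloxy)-6-(methoxymethoxy)-4-methylbenzoyl]-3-methoxybenzoate | COC(=O)c1cc(OCc2ccccc2)cc(OC)c1C(=O)c1c(OCOC)cc(C)cc1OCc1ccccc1 | intermediate
24 | methyl 5-(benzyloxy)-2-[2-(benzyloxy)-6-hydroxy-4-methylbenzoyl]-3-methoxybenzoate | COC(=O)c1cc(OCc2ccccc2)cc(OC)c1C(=O)c1c(O)cc(C)cc1OCc1ccccc1 | intermediate
25 | methyl 2-[2-(acetyloxy)-6-(benzyloxy)-4-methylbenzoyl]-5-(benzyloxy)-3-methoxybenzoate | COC(=O)c1cc(OCc2ccccc2)cc(OC)c1C(=O)c1c(OC(C)=O)cc(C)cc1OCc1ccccc1 | intermediate
26 | penibenzophenone C, methyl 2-[2-(acetyloxy)-6-hydroxy-4-methylbenzoyl]-5-hydroxy-3-methoxybenzoate | COC(=O)c1cc(O)cc(OC)c1C(=O)c1c(O)cc(C)cc1OC(C)=O | target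

**Step count and risk**

Total step count: 13. Longest linear sequence: 10 steps (steps 1–5 and 9–13 from orcinol). The diene branch (steps 6–8) has 3 steps and joins at step 9.

Steps most likely to fail:

1. Step 9. The diene may add in the reverse orientation under the influence of the ester, or be consumed by Michael addition without ring closure or by hydrolysis before it cycloadds. The fallback removes the competing acceptor from the alkyne, so that the ketone alone dictates the orientation. It sets out from aldehyde 6 and returns at 22.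
   - The lithium acetylide of 3,3,3-triethoxyprop-1-yne F1 (n-BuLi, THF, −78 °C) would add to 6 to give the orthoester carbinol 1-[2-(benzyloxy)-6-(methoxymethoxy)-4-methylphenyl]-4,4,4-triethoxybut-2-yn-1-ol F2.
   - MnO2 in CH2Cl2 would oxidise this to the ynone orthoester 1-[2-(benzyloxy)-6-(methoxymethoxy)-4-methylphenyl]-4,4,4-triethoxybut-2-yn-1-one F3.
   - Cycloaddition of F3 with diene 19 in toluene at 80 °C would give the cyclohexadiene cycloadduct F4, which is not isolated.
   - Dilute aqueous acid would eliminate methanol, remove the silyl group and hydrolyse the orthoester to ethyl 2-[2-(benzyloxy)-6-(methoxymethoxy)-4-methylbenzoyl]-5-hydroxy-3-methoxybenzoate F5.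
   - Transesterification with NaOMe in MeOH would then give 22.

2. Step 3. Deprotonation at the benzylic position of the benzyl ether, followed by [1,2]-Wittig rearrangement, or metalation beside the methyl group, may compete with lithiation between the two oxygens. The fallback formylates before the oxygens are differentiated, so that no benzyl group is present during the lithiation. It sets out from orcinol 1 and returns at 6, replacing steps 1–3.
   - MOMCl and iPr2NEt would give 1,3-bis(methoxymethoxy)-5-methylbenzene F6.
   - n-BuLi in THF at 0 °C would give [2,6-bis(methoxymethoxy)-4-methylphenyl]lithium F7, which with DMF would give 2,6-bis(methoxymethoxy)-4-methylbenzaldehyde F8.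
   - HCl in MeOH would free 2,6-dihydroxy-4-methylbenzaldehyde F9.
   - One equivalent of BnBr with K2CO3 in acetone would give 2-(benzyloxy)-6-hydroxy-4-methylbenzaldehyde F10, the second phenol being held back by its chelate to the aldehyde.
   - MOMCl and iPr2NEt would then give 6.

3. Step 4. The lithiated propiolate may decompose, or may add only sluggishly to the hindered, electron-rich aldehyde, with base-induced side reactions of the ynoate taking over. The fallback attaches a robust alkyne first and builds the ester onto it afterwards. It sets out from 6 and returns at 10.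
   - HC≡CMgBr in THF at 0 °C would give 1-[2-(benzyloxy)-6-(methoxymethoxy)-4-methylphenyl]prop-2-yn-1-ol F11.
   - t-BuMe2SiCl and imidazole in DMF would give its tert-butyldimethylsilyl ether F12.
   - n-BuLi in THF at −78 °C would give the lithium acetylide of the silyl ether F13, which with methyl chloroformate would give methyl 4-[2-(benzyloxy)-6-(methoxymethoxy)-4-methylphenyl]-4-[(tert-butyldimethylsilyl)oxy]but-2-ynoate F14.
   - Bu4NF buffered with AcOH in THF at 0 °C would remove the silyl group and give 10.

**Further compounds**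

F1 | step 9 | (3,3,3-triethoxyprop-1-yn-1-yl)lithium (not isolated) | CCOC(OCC)(OCC)C#C[Li]
F2 | step 9 | 1-[2-(benzyloxy)-6-(methoxymethoxy)-4-methylphenyl]-4,4,4-triethoxybut-2-yn-1-ol (racemic) | CCOC(OCC)(OCC)C#CC(O)c1c(OCOC)cc(C)cc1OCc1ccccc1
F3 | step 9 | 1-[2-(benzyloxy)-6-(methoxymethoxy)-4-methylphenyl]-4,4,4-triethoxybut-2-yn-1-one | CCOC(OCC)(OCC)C#CC(=O)c1c(OCOC)cc(C)cc1OCc1ccccc1
F4 | step 9 | [2-(benzyloxy)-6-(methoxymethoxy)-4-methylphenyl][6,6-dimethoxy-2-(triethoxymethyl)-4-(trimethylsilyloxy)cyclohexa-1,4-dien-1-yl]methanone (not isolated) | CCOC(OCC)(OCC)C1=C(C(=O)c2c(OCOC)cc(C)cc2OCc2ccccc2)C(OC)(OC)C=C(O[Si](C)(C)C)C1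
F5 | step 9 | ethyl 2-[2-(benzyloxy)-6-(methoxymethoxy)-4-methylbenzoyl]-5-hydroxy-3-methoxybenzoate | CCOC(=O)c1cc(O)cc(OC)c1C(=O)c1c(OCOC)cc(C)cc1OCc1ccccc1
F6 | step 3 | 1,3-bis(methoxymethoxy)-5-methylbenzene | COCOc1cc(C)cc(OCOC)c1
F7 | step 3 | [2,6-bis(methoxymethoxy)-4-methylphenyl]lithium (not isolated) | [Li]c1c(OCOC)cc(C)cc1OCOC
F8 | step 3 | 2,6-bis(methoxymethoxy)-4-methylbenzaldehyde | COCOc1cc(C)cc(OCOC)c1C=O
F9 | step 3 | 2,6-dihydroxy-4-methylbenzaldehyde | Cc1cc(O)c(C=O)c(O)c1
F10 | step 3 | 2-(benzyloxy)-6-hydroxy-4-methylbenzaldehyde | Cc1cc(O)c(C=O)c(OCc2ccccc2)c1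
F11 | step 4 | 1-[2-(benzyloxy)-6-(methoxymethoxy)-4-methylphenyl]prop-2-yn-1-ol (racemic) | C#CC(O)c1c(OCOC)cc(C)cc1OCc1ccccc1
F12 | step 4 | tert-butyl({1-[2-(benzyloxy)-6-(methoxymethoxy)-4-methylphenyl]prop-2-yn-1-yl}oxy)dimethylsilane (racemic) | C#CC(O[Si](C)(C)C(C)(C)C)c1c(OCOC)cc(C)cc1OCc1ccccc1
F13 | step 4 | lithium acetylide of F12 (racemic, not isolated) | [Li]C#CC(O[Si](C)(C)C(C)(C)C)c1c(OCOC)cc(C)cc1OCc1ccccc1
F14 | step 4 | methyl 4-[2-(benzyloxy)-6-(methoxymethoxy)-4-methylphenyl]-4-[(tert-butyldimethylsilyl)oxy]but-2-ynoate (racemic) | COC(=O)C#CC(O[Si](C)(C)C(C)(C)C)c1c(OCOC)cc(C)cc1OCc1ccccc1
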